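Numbers refer to the compound list that follows the steps. Isoflavone numbering (O1, C2, C3, C4, C4a, C5 to C8, C8a; primed numbers for the 3-aryl ring) is used for every intermediate, also before ring C exists.

## Analysis of the target

Compound 33 is an isoflavone: a benzo ring (ring A) fused to a 4-pyranone (ring C: O1, C2, C3, C4, C4a, C8a), with an aryl group (ring B) on C3. Ring A carries hydroxyls at C5 and C7 and a 3-hydroxy-3-methylbutyl chain at C6 between them. Ring B carries hydroxyls at C2' and C4' and a prenyl group at C3' between them. There is no stereocentre and no alkene geometry to set, so the problem is one of regiochemistry and functional-group tolerance. The prenyl alkene and the tertiary carbinol each sit next to phenols, so acid can close dimethylchroman rings; the alkene also rules out a final hydrogenolysis and would trap any electrophilic carbene. The hard points are to place the chain at C6 and not at C8, to place the prenyl group at C3', and to tell five hydroxyls apart. The strategy rests on C3: it is a single carbon whose only substituent is ring B, flanked by C2–H and the C4 carbonyl. Without it, ring C is the five-membered ring of a benzofuran-3-one (O1, C2, C4, C4a, C8a), so the isoflavone is a benzofuranone plus one inserted aryl-bearing carbon.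

## Retrosynthetic reasoning

**Unmasking (33 from 32).** The last step should only remove protecting groups, and it cannot be a hydrogenolysis because the prenyl alkene is then present. In 32 the oxygens at C5, C7 and C4' are methoxymethyl ethers, the chain carbinol is a triethylsilyl ether and O2' is free. All four groups should fall in one treatment with dilute acid.

**C3'–prenyl bond (32 from 30; 30 from 26 and 29; 29 from 27).** The bond between C3' and the prenyl CH2 is cut as a retro-Claisen step: 32 arises by a [3,3] shift of the 1,1-dimethylallyl ether 30. Of the two carbons ortho to O2', only C3' is free, and the shift inverts the allyl unit, so the tertiary ether gives the normal prenyl group. Ether 30 comes from phenol 26 and carbonate 29 by palladium-catalysed O-allylation, and 29 from alcohol 27. The prenyl group is attached this late on purpose, because an alkene anywhere in the molecule would compete for the carbene of the key step.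

**O2' (26 from 25).** O2' must be the one phenol that can be freed alone. In 25 it is a benzyl ether, cleaved by hydrogenolysis while the chromone C2=C3 bond is the only other reducible π bond.

**Ring C (25 from 15 and 22).** Excising C3 with its aryl group cuts C3–C2 and C3–C4 and restores the C2–C4 bond. This contracts the pyranone to the furan ring of 15, the silyl enol ether of a benzofuran-3-one. The excised carbon becomes arylchlorocarbene 23, stored as chlorodiazirine 22. This cut is preferred to those at O1–C2, C3–C1' or C4–C4a for three reasons: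
- it joins two simple aromatic pieces in one step;
- it gives ring C at the right oxidation level, with no condensation, dehydration or oxidation to follow;
- it takes the ring A regiochemistry from a five-membered ring in which O1 is already placed.

In the forward direction the carbene must add to the enol ether π bond of 15 and to nothing else. Cyclopropane 24 must then open between the two oxygen-bearing carbons, with loss of chloride and of the silyl group. Both partners are therefore kept free of alkenes and O–H bonds.

**Benzofuranone (15 from 14; 14 from 12; 12 from 10 and 11).** Silyl enol ether 15 is made from ketone 14. The C4–C4a bond of 14 is cut to aryl bromide 12, whose aryllithium 13 closes onto a Weinreb amide. The O1–C2 bond of 12 is cut to bromophenol 10 and chloroacetamide 11. An anionic closure is chosen because the acetals and the silyl ether would not survive an acid-mediated acylation.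

**O1 and the bromide (10 from 9; 9 from 7).** Phenol 9 is symmetric, so its two ortho positions are equivalent and bromination can give only 10. Because O1 is para to the chain, the chain must end at C6 and cannot end at C8. The C–O bond of 9 is traced to a C–H bond of 7. That hydrogen is meta to both ether oxygens, out of reach of electrophilic substitution or directed lithiation. It is, however, the only ring hydrogen without an ortho neighbour, which is what sterically governed iridium-catalysed borylation selects (boronate 8, then oxidation).

**Chain (7 from 6; 6 from 5; 5 from 2 and 3; 2 from 1).** The carbinol of 6 is the Markovnikov hydrate of prenyl arene 5 and is silylated to 7. The aryl–CH2 bond of 5 is cut to aryllithium 4 and prenyl bromide 3. The carbon between the two acetal oxygens of 2 is the most acidic, so lithiation puts the chain exactly where C6 will be. Compound 2 is the bis-acetal of 1.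

**Diazirine (22 from 21; 21 from 19; 19 from 18; 18 from 17; 17 from 16).** Diazirine 22 is the oxidation product of amidinium salt 21 (Graham reaction), which comes from nitrile 19. The two ring B oxygens need different groups, and that is easiest at the aldehyde stage. In 16 the ortho hydroxyl is held in a hydrogen bond to the formyl group, so the para hydroxyl is acetalised first (17) and the ortho one benzylated afterwards (18). A nitrile offers no such handle, so the nitrile is made from the aldehyde (18 to 19).

## Alternatives that were turned down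

**Alternative 1:** The C3–C4 bond is cut. In the forward step a triazolium-derived N-heterocyclic carbene turns the ring A aldehyde of keto aldehyde A2 into an acyl anion equivalent, which adds to the tethered ring B ketone and closes ring C as the racemic 3-hydroxyisoflavanone A1.
- For: this crossed aldehyde–ketone benzoin is an established way to 3-hydroxychroman-4-ones, so on precedent it is stronger than the chosen key step. The prenyl group travels with ring B, so no late Claisen sequence is needed. The ring A regiochemistry is equally secure.
- Against: the aldehyde of A2 lies between two ortho oxygen substituents, and the ketone is very electron-rich and ortho-substituted, so both partners are poor. The O–CH2 protons next to the ketone are acidic, and under the basic conditions an intramolecular aldol condensation to a 2-aroylbenzofuran competes. A1 carries a C3 stereocentre that is made only to be destroyed. A1 is also one dehydration away from the isoflavone, and that requires activating a tertiary α-hydroxy ketone in the presence of acetals, a silyl ether and the prenyl alkene. Building A2 also needs a halogenation next to the ring B ketone with the alkene present.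
- Comparison: the chosen strategy gives the aromatic pyranone directly, with no redox or dehydration adjustment and no base-sensitive keto aldehyde. Its price is an unprecedented substrate class.

**Alternative 2:** The C4–C4a bond is cut. In the forward step the (Z)-3-aryloxy-2-arylacrylic acid A4 is activated as a mixed anhydride and acylates the ortho carbon of ring A, closing ring C to the tetrakis(methoxymethyl) ether A3.
- For: the two ortho positions of the ring A aryl ether are equivalent, so the regiochemistry is as safe as in the chosen route. Ring A is a strong nucleophile. The reaction type is classical, so precedent is again stronger, and A3 is one deprotection from the target.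
- Against: the activation releases a strong acid next to four acetals, a free tertiary carbinol and a prenyl alkene ortho to oxygen. Acetal loss, ionisation of the carbinol and chroman closure are all expected. Only the isomer of A4 with aryloxy and carboxyl cis can close, and the usual routes to such acids give mixtures of isomers. The acylating carbon is deactivated by the β-aryloxy group.
- Comparison: the chosen strategy forms ring C under buffered, essentially neutral conditions, at a stage where neither the alkene nor a free carbinol is present.

**Alternative 3:** Ring B itself is cut (C2'–C3', C4'–C5', C1'–C2', C5'–C6') and built on a preformed chromone. In the forward step irradiation of diazo enone A6 triggers a Wolff shift to a vinylketene, which adds siloxyalkyne A7. Opening of the cyclobutenone and six-electron electrocyclisation then give phenol A5.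
- For: hydroxyl, prenyl and silyloxy groups are placed on ring B in one step with complete regiocontrol. O2' emerges free and O4' differentiated, and the prenyl group arrives without hydrogenolysis, allylation or Claisen steps. On these points, and on precedent for the reaction type, it is stronger than the chosen route.
- Against: ring C still has to be made first by a classical route. The chromone must then be extended at C3 to A6 without acid, since the usual formylating closures are strongly acidic. The chromone chromophore competes for the light and is itself photoreactive. A7 is a sensitive reagent that needs its own multistep preparation. The overall count is clearly higher.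
- Comparison: the chosen strategy spends its steps on two plain aromatic building blocks and forms ring C and the C3–C1' connection together.

Key step: step 15

Remark (assumption on the chemistry): diazirine 22 is assumed to be too labile to store, so step 14 is run directly before step 15 and its solution is used without concentration.

## Route

Step 1
Reactants: 1 resorcinol
Product: 2 1,3-bis(methoxymethoxy)benzene
Conditions: NaH, MOMCl, DMF, 0 °C → rt
Reagents that add atoms: chloromethyl methyl ether, COCCl
Why: Williamson-type acetalisation of both phenoxides; the two acetal groups later direct lithiation to the carbon between them and tolerate all basic and organometallic steps.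

Step 2
Reactants: 2 1,3-bis(methoxymethoxy)benzene; 3 1-bromo-3-methylbut-2-ene (prenyl bromide)
Product: 5 1,3-bis(methoxymethoxy)-2-(3-methylbut-2-en-1-yl)benzene, via aryllithium 4 (not isolated)
Conditions: n-BuLi, THF, 0 °C; then CuI (10 mol %), 3, −78 °C → rt
Reagents that add atoms: none
Why: Directed ortho-metalation removes the hydrogen between the two chelating acetal oxygens, and copper-assisted SN2 alkylation by the allylic bromide should put the five-carbon chain on that carbon, the future C6.

Step 3
Reactants: 5 1,3-bis(methoxymethoxy)-2-(3-methylbut-2-en-1-yl)benzene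
Product: 6 4-[2,6-bis(methoxymethoxy)phenyl]-2-methylbutan-2-ol
Conditions: Co(acac)2 (20 mol %), PhSiH3, O2 (1 atm), THF, rt; aq. Na2S2O3 work-up
Reagents that add atoms: dioxygen, O=O
Why: Mukaiyama hydration: hydrogen-atom transfer to the trisubstituted alkene gives the tertiary radical, which is trapped by oxygen and reduced, so the Markovnikov tertiary alcohol is expected; the acetals are inert.

Step 4
Reactants: 6 4-[2,6-bis(methoxymethoxy)phenyl]-2-methylbutan-2-ol
Product: 7 triethyl({4-[2,6-bis(methoxymethoxy)phenyl]-2-methylbutan-2-yl}oxy)silane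
Conditions: Et3SiCl, imidazole, DMAP (cat.), DMF, 40 °C
Reagents that add atoms: chlorotriethylsilane, CC[Si](Cl)(CC)CC
Why: Silylation of the tertiary alcohol removes the only O–H bond of the ring A fragment, which would otherwise quench organolithiums and the carbene; the silyl chloride is used in place of a silyl triflate to keep the aryl acetals safe.

Step 5
Reactants: 7 triethyl({4-[2,6-bis(methoxymethoxy)phenyl]-2-methylbutan-2-yl}oxy)silane
Product: 9 3,5-bis(methoxymethoxy)-4-[3-methyl-3-(triethylsilyloxy)butyl]phenol, via arylboronate 8 (not isolated)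
Conditions: [Ir(OMe)(cod)]2 (2 mol %), 4,4'-di-tert-butyl-2,2'-bipyridine, B2pin2, THF, 70 °C; then aq. NaOH, H2O2, 0 °C
Reagents that add atoms: bis(pinacolato)diboron, CC1(C)OB(OC1(C)C)B1OC(C)(C)C(C)(C)O1 (boron of 8); hydrogen peroxide, OO (phenol oxygen of 9)
Why: Sterically controlled iridium-catalysed C–H borylation (Hartwig–Miyaura type) should reach only the ring hydrogen that has no ortho substituent, para to the chain, and oxidation of the C–B bond gives the phenol that becomes O1. Because 9 is symmetric, the chain is thereby fixed para to O1, that is at C6.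

Step 6
Reactants: 9 3,5-bis(methoxymethoxy)-4-[3-methyl-3-(triethylsilyloxy)butyl]phenol
Product: 10 2-bromo-3,5-bis(methoxymethoxy)-4-[3-methyl-3-(triethylsilyloxy)butyl]phenol
Conditions: NBS (1.0 equiv), CH2Cl2, −78 → −20 °C
Reagents that add atoms: N-bromosuccinimide, O=C1CCC(=O)N1Br
Why: Electrophilic bromination ortho to the free hydroxyl; the two ortho positions are equivalent, so one equivalent at low temperature should give a single monobromide.

Step 7
Reactants: 10 2-bromo-3,5-bis(methoxymethoxy)-4-[3-methyl-3-(triethylsilyloxy)butyl]phenol; 11 2-chloro-N-methoxy-N-methylacetamide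
Product: 12 2-{2-bromo-3,5-bis(methoxymethoxy)-4-[3-methyl-3-(triethylsilyloxy)butyl]phenoxy}-N-methoxy-N-methylacetamide
Conditions: K2CO3, NaI (cat.), DMF, 50 °C
Reagents that add atoms: none
Why: Williamson O-alkylation of the phenoxide by the α-chloro amide under iodide catalysis; it installs the carbons that become C2 and C4 with the acyl carbon as a Weinreb amide.

Step 8
Reactants: 12 2-{2-bromo-3,5-bis(methoxymethoxy)-4-[3-methyl-3-(triethylsilyloxy)butyl]phenoxy}-N-methoxy-N-methylacetamide
Product: 14 4,6-bis(methoxymethoxy)-5-[3-methyl-3-(triethylsilyloxy)butyl]-1-benzofuran-3(2H)-one, via aryllithium 13 (not isolated)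
Conditions: t-BuLi (2.1 equiv), THF, −78 °C; then aq. NH4Cl
Reagents that add atoms: none
Why: Parham cyclisation: bromine–lithium exchange should outrun deprotonation at low temperature, and the aryllithium adds in a 5-exo mode to the Weinreb amide, whose chelated adduct holds until work-up so that the ketone is not attacked again.

Step 9
Reactants: 14 4,6-bis(methoxymethoxy)-5-[3-methyl-3-(triethylsilyloxy)butyl]-1-benzofuran-3(2H)-one
Product: 15 tert-butyl({4,6-bis(methoxymethoxy)-5-[3-methyl-3-(triethylsilyloxy)butyl]-1-benzofuran-3-yl}oxy)dimethylsilane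
Conditions: t-BuMe2SiOTf, Et3N, CH2Cl2, −78 → 0 °C
Reagents that add atoms: tert-butyldimethylsilyl trifluoromethanesulfonate, CC(C)(C)[Si](C)(C)OS(=O)(=O)C(F)(F)F
Why: Soft enolisation and O-silylation; the gain of furan aromaticity should make O-silylation complete, and the short low-temperature exposure spares the acetals.

Step 10
Reactants: 16 2,4-dihydroxybenzaldehyde
Product: 17 2-hydroxy-4-(methoxymethoxy)benzaldehyde
Conditions: MOMCl (1.1 equiv), K2CO3, acetone, 0 °C → rt
Reagents that add atoms: chloromethyl methyl ether, COCCl
Why: The 2-hydroxyl is tied up in a hydrogen bond to the formyl oxygen, so the more acidic and more accessible 4-hydroxyl should be alkylated selectively.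

Step 11
Reactants: 17 2-hydroxy-4-(methoxymethoxy)benzaldehyde
Product: 18 2-(benzyloxy)-4-(methoxymethoxy)benzaldehyde
Conditions: BnBr, K2CO3, DMF, 60 °C
Reagents that add atoms: benzyl bromide, BrCc1ccccc1
Why: Williamson benzylation of the remaining chelated phenol under slightly forcing conditions; the benzyl ether is the one group that can later be removed without touching acetals or silyl ethers.

Step 12
Reactants: 18 2-(benzyloxy)-4-(methoxymethoxy)benzaldehyde
Product: 19 2-(benzyloxy)-4-(methoxymethoxy)benzonitrile
Conditions: I2, aq. NH3, THF, rt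
Reagents that add atoms: ammonia, N
Why: Oxidative conversion of an aldehyde to a nitrile: condensation with ammonia, N-iodination and loss of hydrogen iodide; the basic medium keeps the acetal intact.

Step 13
Reactants: 19 2-(benzyloxy)-4-(methoxymethoxy)benzonitrile
Product: 21 2-(benzyloxy)-4-(methoxymethoxy)benzamidinium chloride, via silylated amidinate 20 (not isolated)
Conditions: LiN(SiMe3)2, THF, 0 °C → rt; then MeOH, NH4Cl, 0 °C → rt
Reagents that add atoms: lithium bis(trimethylsilyl)amide, [Li]N([Si](C)(C)C)[Si](C)(C)C (second nitrogen); ammonium chloride, [NH4+].[Cl-] (chloride counter-ion)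
Why: Addition of the silylamide to the nitrile gives the silylated amidinate; methanolysis of the N–Si bonds and salt formation with the weak acid ammonium chloride avoid the strong acid that would cleave the acetal.

Step 14
Reactants: 21 2-(benzyloxy)-4-(methoxymethoxy)benzamidinium chloride
Product: 22 3-[2-(benzyloxy)-4-(methoxymethoxy)phenyl]-3-chloro-3H-diazirine
Conditions: LiCl, DMSO; aq. NaOCl, 0–10 °C; extraction into hexane/MTBE, cold solution used at once
Reagents that add atoms: sodium hypochlorite, [Na+].[O-]Cl, with lithium chloride, [Li+].[Cl-], as chloride reservoir (chlorine on carbon)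
Why: Graham reaction: N-chlorination of the amidine, base-induced N–N ring closure and return of chloride to carbon should give the 3-aryl-3-chlorodiazirine; the two donor oxygens make it labile, hence no concentration and immediate use.

Step 15
Reactants: 15 tert-butyl({4,6-bis(methoxymethoxy)-5-[3-methyl-3-(triethylsilyloxy)butyl]-1-benzofuran-3-yl}oxy)dimethylsilane; 22 3-[2-(benzyloxy)-4-(methoxymethoxy)phenyl]-3-chloro-3H-diazirine
Product: 25 3-[2-(benzyloxy)-4-(methoxymethoxy)phenyl]-5,7-bis(methoxymethoxy)-6-[3-methyl-3-(triethylsilyloxy)butyl]-4H-chromen-4-one, via arylchlorocarbene 23 (not isolated), via chlorocyclopropane 24 (not isolated)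
Conditions: 22 (2.5 equiv, cold solution, added in portions), Na2CO3, MeCN, 0 → 45 °C, dark
Reagents that add atoms: none
Why: Proposed new method: warming 22 expels nitrogen and releases singlet arylchlorocarbene 23, which adds in a [2+1] fashion to the most electron-rich π bond present, the silyl enol ether bond of furan 15 (isoflavone C2 and C4), forming the bonds C3–C2 and C3–C4 of chlorocyclopropane 24. Ionisation of the C–Cl bond, helped by the dioxygenated aryl group, triggers disrotatory two-electron electrocyclic opening that cleaves the old C2–C4 bond, because only this bond lies opposite the carbon that loses chloride and only this cleavage gives a cation stabilised by O1 at C2 and by the silyloxy group at C4; chloride then takes the silyl group and leaves the aromatic 4-pyranone. Ring C is thus closed by one-carbon ring expansion of the five-membered ring (cyclopropanation, then electrocyclic ring opening), not by a cyclisation, and 25 has no stereocentre, those of 24 being erased. The closest known reactions are the Ciamician–Dennstedt-type insertion of arylchlorocarbenes from chlorodiazirines into indoles, pyrroles and indenes and the halocarbene ring expansion of cyclic silyl enol ethers; 3-silyloxybenzofurans have not been used. The step needs chemoselectivity for the enol ether over the arene rings and over the benzylic C–H bonds of the ortho benzyloxy group, which the nucleophilicity of C2, a high concentration of 15 and the absence of any other alkene or O–H bond should secure. The orientation of chlorine in 24 is not controlled, but a benzylic, donor-stabilised cation should let both epimers ionise. Na2CO3 buffers traces of acid, which could open 24 by protodesilylation toward a 2-benzylidene benzofuranone.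

Step 16
Reactants: 25 3-[2-(benzyloxy)-4-(methoxymethoxy)phenyl]-5,7-bis(methoxymethoxy)-6-[3-methyl-3-(triethylsilyloxy)butyl]-4H-chromen-4-one
Product: 26 3-[2-hydroxy-4-(methoxymethoxy)phenyl]-5,7-bis(methoxymethoxy)-6-[3-methyl-3-(triethylsilyloxy)butyl]-4H-chromen-4-one
Conditions: H2 (1 atm), Pd/C, EtOAc, rt
Reagents that add atoms: none
Why: Hydrogenolysis of the benzyl ether; in ethyl acetate at atmospheric pressure the conjugated trisubstituted C2=C3 bond of the chromone and the silyl ether should survive if the reaction is stopped at full conversion.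

Step 17
Reactants: 27 2-methylbut-3-en-2-ol
Product: 29 methyl 2-methylbut-3-en-2-yl carbonate, via lithium alkoxide 28 (not isolated)
Conditions: n-BuLi, THF, −78 °C; then ClCO2Me, −78 → 0 °C
Reagents that add atoms: methyl chloroformate, COC(=O)Cl
Why: Acylation of the preformed lithium alkoxide is the reliable way to a tertiary allylic carbonate, which ionises readily with zerovalent palladium.

Step 18
Reactants: 26 3-[2-hydroxy-4-(methoxymethoxy)phenyl]-5,7-bis(methoxymethoxy)-6-[3-methyl-3-(triethylsilyloxy)butyl]-4H-chromen-4-one; 29 methyl 2-methylbut-3-en-2-yl carbonate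
Product: 30 3-[4-(methoxymethoxy)-2-(2-methylbut-3-en-2-yloxy)phenyl]-5,7-bis(methoxymethoxy)-6-[3-methyl-3-(triethylsilyloxy)butyl]-4H-chromen-4-one
Conditions: Pd(PPh3)4 (5 mol %), THF, 0 °C → rt
Reagents that add atoms: none
Why: Tsuji–Trost O-allylation: zerovalent palladium ionises the carbonate, the methoxide released deprotonates the phenol, and under kinetic control the phenoxide should attack the more substituted allyl terminus to give the tertiary ether.

Step 19
Reactants: 30 3-[4-(methoxymethoxy)-2-(2-methylbut-3-en-2-yloxy)phenyl]-5,7-bis(methoxymethoxy)-6-[3-methyl-3-(triethylsilyloxy)butyl]-4H-chromen-4-one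
Product: 32 3-[2-hydroxy-4-(methoxymethoxy)-3-(3-methylbut-2-en-1-yl)phenyl]-5,7-bis(methoxymethoxy)-6-[3-methyl-3-(triethylsilyloxy)butyl]-4H-chromen-4-one, via ortho-dienone 31 (not isolated)
Conditions: PhNEt2, 130 °C
Reagents that add atoms: none
Why: Aromatic Claisen rearrangement: the [3,3] shift inverts the allyl unit and should deliver a normal prenyl group to C3', the only free ortho position, after which tautomerisation restores the phenol. The basic solvent suppresses acid-catalysed chroman formation.

Step 20
Reactants: 32 3-[2-hydroxy-4-(methoxymethoxy)-3-(3-methylbut-2-en-1-yl)phenyl]-5,7-bis(methoxymethoxy)-6-[3-methyl-3-(triethylsilyloxy)butyl]-4H-chromen-4-one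
Product: 33 3-[2,4-dihydroxy-3-(3-methylbut-2-en-1-yl)phenyl]-5,7-dihydroxy-6-(3-hydroxy-3-methylbutyl)-4H-chromen-4-one
Conditions: aq. HCl (2 M)/MeOH 1:4, 40 °C, stopped when the last acetal is gone
Reagents that add atoms: none
Why: Acid-catalysed acetal exchange removes the three methoxymethyl ethers and the silyl ether is solvolysed at silicon. Dilute acid at modest temperature is chosen because acetal cleavage should be faster than protonation of the trisubstituted alkene or ionisation of the tertiary carbinol.

## Compound list

1 | resorcinol (benzene-1,3-diol) | Oc1cccc(O)c1 | starting material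
2 | 1,3-bis(methoxymethoxy)benzene | COCOc1cccc(OCOC)c1 | intermediate
3 | 1-bromo-3-methylbut-2-ene (prenyl bromide) | CC(C)=CCBr | starting material
4 | [2,6-bis(methoxymethoxy)phenyl]lithium | [Li]c1c(OCOC)cccc1OCOC | intermediate
5 | 1,3-bis(methoxymethoxy)-2-(3-methylbut-2-en-1-yl)benzene | COCOc1cccc(OCOC)c1CC=C(C)C | intermediate
6 | 4-[2,6-bis(methoxymethoxy)phenyl]-2-methylbutan-2-ol | COCOc1cccc(OCOC)c1CCC(C)(C)O | intermediate
7 | triethyl({4-[2,6-bis(methoxymethoxy)phenyl]-2-methylbutan-2-yl}oxy)silane | COCOc1cccc(OCOC)c1CCC(C)(C)O[Si](CC)(CC)CC | intermediate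
8 | 2-{3,5-bis(methoxymethoxy)-4-[3-methyl-3-(triethylsilyloxy)butyl]phenyl}-4,4,5,5-tetramethyl-1,3,2-dioxaborolane | COCOc1cc(B2OC(C)(C)C(C)(C)O2)cc(OCOC)c1CCC(C)(C)O[Si](CC)(CC)CC | intermediate
9 | 3,5-bis(methoxymethoxy)-4-[3-methyl-3-(triethylsilyloxy)butyl]phenol | COCOc1cc(O)cc(OCOC)c1CCC(C)(C)O[Si](CC)(CC)CC | intermediate
10 | 2-bromo-3,5-bis(methoxymethoxy)-4-[3-methyl-3-(triethylsilyloxy)butyl]phenol | COCOc1cc(O)c(Br)c(OCOC)c1CCC(C)(C)O[Si](CC)(CC)CC | intermediate
11 | 2-chloro-N-methoxy-N-methylacetamide | CON(C)C(=O)CCl | starting material
12 | 2-{2-bromo-3,5-bis(methoxymethoxy)-4-[3-methyl-3-(triethylsilyloxy)butyl]phenoxy}-N-methoxy-N-methylacetamide | CON(C)C(=O)COc1cc(OCOC)c(CCC(C)(C)O[Si](CC)(CC)CC)c(OCOC)c1Br | intermediate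
13 | {2-[2-(methoxy(methyl)amino)-2-oxoethoxy]-4,6-bis(methoxymethoxy)-5-[3-methyl-3-(triethylsilyloxy)butyl]phenyl}lithium | CON(C)C(=O)COc1cc(OCOC)c(CCC(C)(C)O[Si](CC)(CC)CC)c(OCOC)c1[Li] | intermediate
14 | 4,6-bis(methoxymethoxy)-5-[3-methyl-3-(triethylsilyloxy)butyl]-1-benzofuran-3(2H)-one | O=C1COc2cc(OCOC)c(CCC(C)(C)O[Si](CC)(CC)CC)c(OCOC)c12 | intermediate
15 | tert-butyl({4,6-bis(methoxymethoxy)-5-[3-methyl-3-(triethylsilyloxy)butyl]-1-benzofuran-3-yl}oxy)dimethylsilane | CC(C)(C)[Si](C)(C)Oc1coc2cc(OCOC)c(CCC(C)(C)O[Si](CC)(CC)CC)c(OCOC)c12 | intermediate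
16 | 2,4-dihydroxybenzaldehyde | O=Cc1ccc(O)cc1O | starting material
17 | 2-hydroxy-4-(methoxymethoxy)benzaldehyde | O=Cc1ccc(OCOC)cc1O | intermediate
18 | 2-(benzyloxy)-4-(methoxymethoxy)benzaldehyde | O=Cc1ccc(OCOC)cc1OCc1ccccc1 | intermediate
19 | 2-(benzyloxy)-4-(methoxymethoxy)benzonitrile | N#Cc1ccc(OCOC)cc1OCc1ccccc1 | intermediate
20 | lithium N,N'-bis(trimethylsilyl)-2-(benzyloxy)-4-(methoxymethoxy)benzamidinate | C[Si](C)(C)N=C(c1ccc(OCOC)cc1OCc1ccccc1)N([Li])[Si](C)(C)C | intermediate
21 | 2-(benzyloxy)-4-(methoxymethoxy)benzamidinium chloride | [Cl-].NC(=[NH2+])c1ccc(OCOC)cc1OCc1ccccc1 | intermediate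
22 | 3-[2-(benzyloxy)-4-(methoxymethoxy)phenyl]-3-chloro-3H-diazirine | ClC1(c2ccc(OCOC)cc2OCc2ccccc2)N=N1 | intermediate
23 | [2-(benzyloxy)-4-(methoxymethoxy)phenyl]chlorocarbene | Cl[C]c1ccc(OCOC)cc1OCc1ccccc1 | intermediate
24 | 1-[2-(benzyloxy)-4-(methoxymethoxy)phenyl]-6b-(tert-butyldimethylsilyloxy)-1-chloro-4,6-bis(methoxymethoxy)-5-[3-methyl-3-(triethylsilyloxy)butyl]-1a,6b-dihydro-1H-cyclopropa[b][1]benzofuran (racemic, both epimers at the chlorine-bearing carbon) | ClC1(c2ccc(OCOC)cc2OCc2ccccc2)C2Oc3cc(OCOC)c(CCC(C)(C)O[Si](CC)(CC)CC)c(OCOC)c3C12O[Si](C)(C)C(C)(C)C | intermediate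
25 | 3-[2-(benzyloxy)-4-(methoxymethoxy)phenyl]-5,7-bis(methoxymethoxy)-6-[3-methyl-3-(triethylsilyloxy)butyl]-4H-chromen-4-one | COCOc1ccc(-c2coc3cc(OCOC)c(CCC(C)(C)O[Si](CC)(CC)CC)c(OCOC)c3c2=O)c(OCc2ccccc2)c1 | intermediate
26 | 3-[2-hydroxy-4-(methoxymethoxy)phenyl]-5,7-bis(methoxymethoxy)-6-[3-methyl-3-(triethylsilyloxy)butyl]-4H-chromen-4-one | COCOc1ccc(-c2coc3cc(OCOC)c(CCC(C)(C)O[Si](CC)(CC)CC)c(OCOC)c3c2=O)c(O)c1 | intermediate
27 | 2-methylbut-3-en-2-ol | CC(C)(O)C=C | starting material
28 | lithium 2-methylbut-3-en-2-olate | [Li]OC(C)(C)C=C | intermediate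
29 | methyl 2-methylbut-3-en-2-yl carbonate | COC(=O)OC(C)(C)C=C | intermediate
30 | 3-[4-(methoxymethoxy)-2-(2-methylbut-3-en-2-yloxy)phenyl]-5,7-bis(methoxymethoxy)-6-[3-methyl-3-(triethylsilyloxy)butyl]-4H-chromen-4-one | COCOc1ccc(-c2coc3cc(OCOC)c(CCC(C)(C)O[Si](CC)(CC)CC)c(OCOC)c3c2=O)c(OC(C)(C)C=C)c1 | intermediate
31 | 3-[5-(methoxymethoxy)-6-(3-methylbut-2-en-1-yl)-1-oxocyclohexa-2,4-dien-2-yl]-5,7-bis(methoxymethoxy)-6-[3-methyl-3-(triethylsilyloxy)butyl]-4H-chromen-4-one (racemic) | CC(C)=CCC1C(=O)C(-c2coc3cc(OCOC)c(CCC(C)(C)O[Si](CC)(CC)CC)c(OCOC)c3c2=O)=CC=C1OCOC | intermediate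
32 | 3-[2-hydroxy-4-(methoxymethoxy)-3-(3-methylbut-2-en-1-yl)phenyl]-5,7-bis(methoxymethoxy)-6-[3-methyl-3-(triethylsilyloxy)butyl]-4H-chromen-4-one | CC(C)=CCc1c(OCOC)ccc(-c2coc3cc(OCOC)c(CCC(C)(C)O[Si](CC)(CC)CC)c(OCOC)c3c2=O)c1O | intermediate
33 | 3-[2,4-dihydroxy-3-(3-methylbut-2-en-1-yl)phenyl]-5,7-dihydroxy-6-(3-hydroxy-3-methylbutyl)-4H-chromen-4-one | CC(C)=CCc1c(O)ccc(-c2coc3cc(O)c(CCC(C)(C)O)c(O)c3c2=O)c1O | target

## Step count and least certain steps

Total: 20 steps. Longest linear sequence: 14 steps (steps 1 to 9, 15, 16, 18, 19, 20).

**Step 15 (key step, judged together with its reagent from step 14).** Three processes are most likely to spoil it: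
- decay of the donor-rich diazirine by ionisation of its C–Cl bond before or instead of carbene release;
- insertion of the carbene into the benzylic C–H bonds of its own ortho benzyloxy group, or attack on an arene ring, in competition with addition to the crowded enol ether, whose silyloxy-bearing carbon lies next to the C5 acetal;
- opening of the cyclopropane in the wrong sense under traces of acid.

The fallback uses known chemistry and builds ring C by the deoxybenzoin route. It sets out from aldehyde 18 and bromophenol 10 and comes back at 25.
- Aldehyde 18 is homologated by van Leusen reductive cyanation (p-toluenesulfonylmethyl isocyanide, KOt-Bu, DME, then MeOH) to [2-(benzyloxy)-4-(methoxymethoxy)phenyl]acetonitrile F1.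
- Hydrolysis (KOH, aq. EtOH, reflux) gives [2-(benzyloxy)-4-(methoxymethoxy)phenyl]acetic acid F2.
- Carbodiimide coupling with N,O-dimethylhydroxylamine gives 2-[2-(benzyloxy)-4-(methoxymethoxy)phenyl]-N-methoxy-N-methylacetamide F3.
- Bromophenol 10 is deprotonated (NaH), subjected to bromine–lithium exchange (t-BuLi, THF, −78 °C) and acylated with F3 to give 2-[2-(benzyloxy)-4-(methoxymethoxy)phenyl]-1-{2-hydroxy-4,6-bis(methoxymethoxy)-5-[3-methyl-3-(triethylsilyloxy)butyl]phenyl}ethan-1-one F4.
- Heating F4 with N,N-dimethylformamide dimethyl acetal in toluene supplies C2 and closes the pyranone to 25.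

**Step 8.** Deprotonation next to the amide, or direct attack of the alkyllithium on the amide, may compete with halogen–metal exchange, and proton transfer may quench the aryllithium before it cyclises. The fallback separates metalation from acylation and closes the ring at oxygen instead. It sets out from 10 and comes back at 14. Bromophenol 10 is deprotonated, exchanged with t-BuLi and acylated with 11 to give 2-chloro-1-{2-hydroxy-4,6-bis(methoxymethoxy)-5-[3-methyl-3-(triethylsilyloxy)butyl]phenyl}ethan-1-one F5, which closes to 14 by intramolecular O-alkylation (K2CO3, acetone).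

**Step 18.** Attack at the unsubstituted allyl terminus, or equilibration of the tertiary ether to the linear prenyl ether, would lead after rearrangement to the wrong, reverse-prenyl isomer. The fallback sets out from 26 and comes back at 30. Phenol 26 is alkylated with 3-chloro-3-methylbut-1-yne (CuCl2 cat., DBU, MeCN, 0 °C) to 5,7-bis(methoxymethoxy)-3-[4-(methoxymethoxy)-2-(2-methylbut-3-yn-2-yloxy)phenyl]-6-[3-methyl-3-(triethylsilyloxy)butyl]-4H-chromen-4-one F6. Semi-hydrogenation over Pd/CaCO3 poisoned with Pb(OAc)2 in the presence of quinoline then gives 30.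

**Step 19.** Heating may cleave the tertiary allyl ether to the phenol and a diene, the allyl group may migrate by way of the blocked C1' on to C5', or the new prenyl group may close onto O2'. The fallback sets out from 26 and comes back at 32, leaving out 30. The sodium phenoxide of 26 (NaH, toluene) is C-alkylated at its only free ortho carbon with prenyl bromide 3. Non-polar conditions favour ortho C-alkylation over O-alkylation. This fallback makes no new compound (entry F0).

**Step 20.** Acid may close the prenyl group or the carbinol onto a neighbouring phenol before the slower acetals at O7 and O4' are gone. The fallback avoids protic acid. It sets out from 32 and comes back at 33. Trimethylsilyl triflate with 2,2'-bipyridyl in MeCN at 0 °C transfers silyl groups to the acetal oxygens and the free phenol, giving 3-[3-(3-methylbut-2-en-1-yl)-2,4-bis(trimethylsilyloxy)phenyl]-6-[3-methyl-3-(triethylsilyloxy)butyl]-5,7-bis(trimethylsilyloxy)-4H-chromen-4-one F7. Buffered fluoride (tetrabutylammonium fluoride with acetic acid, THF, 0 °C) then removes all silyl groups to give 33.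

## Further compounds

F1 | step 15 | [2-(benzyloxy)-4-(methoxymethoxy)phenyl]acetonitrile | N#CCc1ccc(OCOC)cc1OCc1ccccc1
F2 | step 15 | [2-(benzyloxy)-4-(methoxymethoxy)phenyl]acetic acid | OC(=O)Cc1ccc(OCOC)cc1OCc1ccccc1
F3 | step 15 | 2-[2-(benzyloxy)-4-(methoxymethoxy)phenyl]-N-methoxy-N-methylacetamide | CON(C)C(=O)Cc1ccc(OCOC)cc1OCc1ccccc1
F4 | step 15 | 2-[2-(benzyloxy)-4-(methoxymethoxy)phenyl]-1-{2-hydroxy-4,6-bis(methoxymethoxy)-5-[3-methyl-3-(triethylsilyloxy)butyl]phenyl}ethan-1-one | O=C(Cc1ccc(OCOC)cc1OCc1ccccc1)c1c(O)cc(OCOC)c(CCC(C)(C)O[Si](CC)(CC)CC)c1OCOC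
F5 | step 8 | 2-chloro-1-{2-hydroxy-4,6-bis(methoxymethoxy)-5-[3-methyl-3-(triethylsilyloxy)butyl]phenyl}ethan-1-one | O=C(CCl)c1c(O)cc(OCOC)c(CCC(C)(C)O[Si](CC)(CC)CC)c1OCOC
F6 | step 18 | 5,7-bis(methoxymethoxy)-3-[4-(methoxymethoxy)-2-(2-methylbut-3-yn-2-yloxy)phenyl]-6-[3-methyl-3-(triethylsilyloxy)butyl]-4H-chromen-4-one | COCOc1ccc(-c2coc3cc(OCOC)c(CCC(C)(C)O[Si](CC)(CC)CC)c(OCOC)c3c2=O)c(OC(C)(C)C#C)c1
F0 | step 19 | none | none
F7 | step 20 | 3-[3-(3-methylbut-2-en-1-yl)-2,4-bis(trimethylsilyloxy)phenyl]-6-[3-methyl-3-(triethylsilyloxy)butyl]-5,7-bis(trimethylsilyloxy)-4H-chromen-4-one | CC(C)=CCc1c(O[Si](C)(C)C)ccc(-c2coc3cc(O[Si](C)(C)C)c(CCC(C)(C)O[Si](CC)(CC)CC)c(O[Si](C)(C)C)c3c2=O)c1O[Si](C)(C)C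
A1 | alternative 1 | racemic 3-[2,4-bis(methoxymethoxy)-3-(3-methylbut-2-en-1-yl)phenyl]-3-hydroxy-5,7-bis(methoxymethoxy)-6-[3-methyl-3-(triethylsilyloxy)butyl]chroman-4-one | O=C1c2c(OCOC)c(CCC(C)(C)O[Si](CC)(CC)CC)c(OCOC)cc2OCC1(O)c1ccc(OCOC)c(CC=C(C)C)c1OCOC
A2 | alternative 1 | 2-{2-[2,4-bis(methoxymethoxy)-3-(3-methylbut-2-en-1-yl)phenyl]-2-oxoethoxy}-4,6-bis(methoxymethoxy)-5-[3-methyl-3-(triethylsilyloxy)butyl]benzaldehyde | O=Cc1c(OCOC)c(CCC(C)(C)O[Si](CC)(CC)CC)c(OCOC)cc1OCC(=O)c1ccc(OCOC)c(CC=C(C)C)c1OCOC
A3 | alternative 2 | 3-[2,4-bis(methoxymethoxy)-3-(3-methylbut-2-en-1-yl)phenyl]-6-(3-hydroxy-3-methylbutyl)-5,7-bis(methoxymethoxy)-4H-chromen-4-one | COCOc1cc2occ(-c3ccc(OCOC)c(CC=C(C)C)c3OCOC)c(=O)c2c(OCOC)c1CCC(C)(C)O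
A4 | alternative 2 | (Z)-2-[2,4-bis(methoxymethoxy)-3-(3-methylbut-2-en-1-yl)phenyl]-3-[4-(3-hydroxy-3-methylbutyl)-3,5-bis(methoxymethoxy)phenoxy]acrylic acid | OC(=O)/C(=C\Oc1cc(OCOC)c(CCC(C)(C)O)c(OCOC)c1)c1ccc(OCOC)c(CC=C(C)C)c1OCOC
A5 | alternative 3 | 3-[2-hydroxy-3-(3-methylbut-2-en-1-yl)-4-(triisopropylsilyloxy)phenyl]-5,7-bis(methoxymethoxy)-6-[3-methyl-3-(triethylsilyloxy)butyl]-4H-chromen-4-one | CC(C)=CCc1c(O[Si](C(C)C)(C(C)C)C(C)C)ccc(-c2coc3cc(OCOC)c(CCC(C)(C)O[Si](CC)(CC)CC)c(OCOC)c3c2=O)c1O
A6 | alternative 3 | 3-[(E)-4-diazo-3-oxobut-1-en-1-yl]-5,7-bis(methoxymethoxy)-6-[3-methyl-3-(triethylsilyloxy)butyl]-4H-chromen-4-one | [N-]=[N+]=CC(=O)/C=C/c1coc2cc(OCOC)c(CCC(C)(C)O[Si](CC)(CC)CC)c(OCOC)c2c1=O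
A7 | alternative 3 | triisopropyl[(5-methylhex-4-en-1-yn-1-yl)oxy]silane | CC(C)=CCC#CO[Si](C(C)C)(C(C)C)C(C)C
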